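**Strategy.** Numbering (longipinane): C1 ketone, C2=C3 enone, C4/C11 bridgeheads, C5 cyclobutane CH, C6 CMe2, C7 (OAng), C9 (OAc), C10 quaternary. The molecule is treated as an oxidized farnesoic acid: an intramolecular vinylketene–alkene [2+2] builds cyclobutane C4–C5–C11–C10 and leaves ketene carbon C5 as a cyclobutanone. The key step disconnects C5–C6: the C5 tosylhydrazone of the bicyclo[3.1.1]heptenone traps the tertiary C6 radical, formed by iron-hydride H-atom transfer to the isopropenyl end of the C10 side chain held cis-1,3 to C5 across the four-membered ring; loss of sulfinate and N2 leaves C5–H. One operation closes the seven-membered ring, creates quaternary C6 and fixes C5.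

Key step: step 15

Remark 1: ring compounds use longipinane locants (methyl carbons: C12 on C3, C13/C14 on C6, C15 on C10; ring bonds C4–C10 and C5–C11); "5,6-seco" means the C5–C6 bond is absent.
Remark 2: the antipodes of the boron reagent (step 2) and of the bisphosphoramide (step 8) are assigned from the accepted facial models of these reagents; the aldehyde face that must be attacked is stated in each step and defines the choice.

Step 1
Reactants: 1 1,1-diethoxy-3-methylbut-2-ene
Product: 2 (E)-4,4-diethoxy-2-methylbut-2-enal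
Conditions: SeO2 (1.2 equiv), pyridine (cat.), EtOH, 78 °C
Reagents that add atoms: selenium dioxide O=[Se]=O
Why: Riley allylic oxidation (ene reaction, then [2,3]-sigmatropic shift) functionalizes the methyl group that ends trans to the acetal-bearing CH and carries on to the (E)-enal, while ethanol as solvent keeps the diethyl acetal intact.

Step 2
Reactants: 2 (E)-4,4-diethoxy-2-methylbut-2-enal; 3 3-methylbut-3-en-2-one
Product: 6 (5R,6E)-8,8-diethoxy-5-hydroxy-2,6-dimethylocta-1,6-dien-3-one, via enol diisopinocampheylborinate 4 (not isolated), via boron aldolate 5 (not isolated)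
Conditions: 3, (−)-Ipc2BCl, Et3N, Et2O, 0 °C; 2, −78 to −20 °C; H2O2, pH 7 buffer, MeOH, 0 °C
Reagents that add atoms: none
Why: Paterson boron aldol, in which the kinetic enol borinate of the methyl ketone adds 1,2 to the enal through a cyclic transition state and the isopinocampheyl ligands direct attack to the Re face of the aldehyde, which sets the carbinol (later C9) as R.

Step 3
Reactants: 6 (5R,6E)-8,8-diethoxy-5-hydroxy-2,6-dimethylocta-1,6-dien-3-one
Product: 7 (3R,5R,6E)-8,8-diethoxy-3-hydroxy-2,6-dimethylocta-1,6-dien-5-yl acetate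
Conditions: SmI2 (0.3 equiv), CH3CHO (8 equiv), THF, −10 °C
Reagents that add atoms: acetaldehyde CC=O
Why: Evans–Tishchenko reduction, in which the samarium-bound hemiacetal of the C5 hydroxyl and acetaldehyde delivers hydride intramolecularly to the ketone through a chair transition state, which gives the 1,3-anti (3R) alcohol (later C7) and at the same time places the acetate on the original hydroxyl (later C9).

Step 4
Reactants: 7 (3R,5R,6E)-8,8-diethoxy-3-hydroxy-2,6-dimethylocta-1,6-dien-5-yl acetate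
Product: 8 (3R,5R,6E)-3-[(tert-butyldimethylsilyl)oxy]-8,8-diethoxy-2,6-dimethylocta-1,6-dien-5-yl acetate
Conditions: TBSCl, imidazole, DMF, rt
Reagents that add atoms: tert-butyldimethylsilyl chloride CC(C)(C)[Si](C)(C)Cl
Why: Imidazole-promoted silylation of the secondary allylic alcohol, under mildly basic conditions to which the acetal and the acetate are inert.

Step 5
Reactants: 8 (3R,5R,6E)-3-[(tert-butyldimethylsilyl)oxy]-8,8-diethoxy-2,6-dimethylocta-1,6-dien-5-yl acetate
Product: 9 (2E,4R,6R)-6-[(tert-butyldimethylsilyl)oxy]-3,7-dimethyl-1-oxoocta-2,7-dien-4-yl acetate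
Conditions: PPTS (cat.), acetone/H2O 10:1, rt
Reagents that add atoms: water O
Why: Acid-catalysed hydrolysis of the α,β-unsaturated acetal, which ionizes far more readily than the TBS ether or the allylic acetate, should unmask the (E)-enal.

Step 6
Reactants: 10 3-methylbut-2-enoyl chloride; 11 prop-2-en-1-ol
Product: 12 prop-2-en-1-yl 3-methylbut-2-enoate
Conditions: pyridine, CH2Cl2, 0 °C
Reagents that add atoms: none
Why: Nucleophilic acyl substitution with a weak base that limits vinylketene formation; any β,γ-unsaturated isomer converges to the same dienolate in step 7.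

Step 7
Reactants: 12 prop-2-en-1-yl 3-methylbut-2-enoate
Product: 14 tert-butyl{[(1Z)-3-methyl-1-(prop-2-en-1-yloxy)buta-1,3-dien-1-yl]oxy}dimethylsilane, via lithium dienolate 13 (not isolated)
Conditions: LiN(iPr)2, THF, −78 °C; TBSCl, DMPU, −78 °C to rt
Reagents that add atoms: tert-butyldimethylsilyl chloride CC(C)(C)[Si](C)(C)Cl
Why: γ-Deprotonation of the senecioate gives the extended enolate, which is O-silylated (silyl ketene acetal formation); the ketene acetal geometry is not relayed to any later stereocenter.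

Step 8
Reactants: 9 (2E,4R,6R)-6-[(tert-butyldimethylsilyl)oxy]-3,7-dimethyl-1-oxoocta-2,7-dien-4-yl acetate; 14 tert-butyl{[(1Z)-3-methyl-1-(prop-2-en-1-yloxy)buta-1,3-dien-1-yl]oxy}dimethylsilane
Product: 16 prop-2-en-1-yl (2E,5S,6E,8R,10R)-8-acetoxy-10-[(tert-butyldimethylsilyl)oxy]-5-hydroxy-3,7,11-trimethyldodeca-2,6,11-trienoate, via trichlorosilyl ether 15 (not isolated)
Conditions: SiCl4 (1.1 equiv), (S,S)-bisphosphoramide [pentane-1,5-diyl-linked bis(N,N′-dimethyl-1,1′-binaphthyl-2,2′-diamine phosphoramide)] (5 mol %), iPr2NEt (10 mol %), CH2Cl2, −78 °C; sat. aq. NaHCO3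
Reagents that add atoms: none
Why: Catalytic enantioselective vinylogous Mukaiyama aldol (Lewis-base-activated SiCl4), in which the dienolate attacks through its γ-carbon on the Si face of the catalyst-bound enal, which sets the (5S) carbinol (later C1, a temporary stereocenter) and gives the (E)-enoate.

Step 9
Reactants: 16 prop-2-en-1-yl (2E,5S,6E,8R,10R)-8-acetoxy-10-[(tert-butyldimethylsilyl)oxy]-5-hydroxy-3,7,11-trimethyldodeca-2,6,11-trienoate
Product: 17 prop-2-en-1-yl (2E,5S,6E,8R,10R)-8-acetoxy-10-[(tert-butyldimethylsilyl)oxy]-3,7,11-trimethyl-5-[(triethylsilyl)oxy]dodeca-2,6,11-trienoate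
Conditions: TESCl, imidazole, DMF, 0 °C
Reagents that add atoms: chlorotriethylsilane CC[Si](Cl)(CC)CC
Why: Standard silylation of the secondary allylic alcohol; the more labile triethylsilyl group is chosen so that it can later be removed beside the TBS ether.

Step 10
Reactants: 17 prop-2-en-1-yl (2E,5S,6E,8R,10R)-8-acetoxy-10-[(tert-butyldimethylsilyl)oxy]-3,7,11-trimethyl-5-[(triethylsilyl)oxy]dodeca-2,6,11-trienoate
Product: 18 (2E,5S,6E,8R,10R)-8-acetoxy-10-[(tert-butyldimethylsilyl)oxy]-3,7,11-trimethyl-5-[(triethylsilyl)oxy]dodeca-2,6,11-trienoic acid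
Conditions: Pd(PPh3)4 (5 mol %), morpholine, THF, rt; pH 4 buffer
Reagents that add atoms: none
Why: Tsuji–Trost deallylation, in which zerovalent palladium ionizes the unsubstituted allyl ester much faster than the hindered secondary allylic acetate and morpholine traps the allyl fragment, so the acid is freed without touching the acetate or the silyl ethers.

Step 11
Reactants: 18 (2E,5S,6E,8R,10R)-8-acetoxy-10-[(tert-butyldimethylsilyl)oxy]-3,7,11-trimethyl-5-[(triethylsilyl)oxy]dodeca-2,6,11-trienoic acid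
Product: 21 (1S,7R,9R)-9-acetoxy-7-[(tert-butyldimethylsilyl)oxy]-1-[(triethylsilyl)oxy]-5,6-secolongipina-3(12),6(13)-dien-5-one (a 7-methyl-2-methylidenebicyclo[3.1.1]heptan-6-one; C15 methyl syn to the C1–C3 bridge; side chain anti; C4/C10/C11 as in the target), via acid chloride 19 (not isolated), via vinylketene 20 (not isolated)
Conditions: 1-chloro-N,N,2-trimethylprop-1-en-1-amine, CH2Cl2, 0 °C; slow addition to Et3N, toluene, 110 °C, 0.005 M
Reagents that add atoms: none
Why: Intramolecular vinylketene–alkene [2+2] cycloaddition (Snider type), in which the ketene carbonyl carbon C5 bonds to the less substituted alkene carbon C11 and the ketene α-carbon C4 to C10 to give the crossed bicyclo[3.1.1]heptan-6-one; the (E)-alkene is transferred suprafacially (C15 methyl syn, chain anti to the C1–C3 bridge), and A(1,3) strain between that methyl and the C1 substituents keeps C1–H in the alkene plane so that the ketene is delivered anti to the silyloxy group, which fixes C4, C10 and C11 in the absolute sense of the target.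

Step 12
Reactants: 21 (1S,7R,9R)-9-acetoxy-7-[(tert-butyldimethylsilyl)oxy]-1-[(triethylsilyl)oxy]-5,6-secolongipina-3(12),6(13)-dien-5-one
Product: 22 (1S,7R,9R)-9-acetoxy-7-[(tert-butyldimethylsilyl)oxy]-1-hydroxy-5,6-secolongipina-3(12),6(13)-dien-5-one
Conditions: PPTS, MeOH/CH2Cl2, 0 °C
Reagents that add atoms: none
Why: Acid-catalysed methanolysis cleaves the secondary TES ether much faster than the more shielded secondary TBS ether.

Step 13
Reactants: 22 (1S,7R,9R)-9-acetoxy-7-[(tert-butyldimethylsilyl)oxy]-1-hydroxy-5,6-secolongipina-3(12),6(13)-dien-5-one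
Product: 24 (7R,9R)-9-acetoxy-7-[(tert-butyldimethylsilyl)oxy]-5,6-secolongipina-2,6(13)-diene-1,5-dione, via β,γ-unsaturated diketone 23 (not isolated)
Conditions: Dess–Martin periodinane, CH2Cl2, 0 °C to rt; aq. Na2S2O3/NaHCO3; crude, DBU (0.1 equiv), CH2Cl2, 0 °C; used at once
Reagents that add atoms: none
Why: Dess–Martin oxidation followed by base-catalysed isomerization through the C2 dienolate moves the exocyclic double bond into conjugation (verbenone-type enone), erases the C1 stereocenter that steered the cycloaddition, and cannot epimerize C11 because the bridgehead between the two carbonyls cannot enolize.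

Step 14
Reactants: 24 (7R,9R)-9-acetoxy-7-[(tert-butyldimethylsilyl)oxy]-5,6-secolongipina-2,6(13)-diene-1,5-dione
Product: 25 C5 (4-methylbenzenesulfonyl)hydrazone of 24
Conditions: TsNHNH2 (1.05 equiv), PPTS (cat.), MgSO4, THF, rt
Reagents that add atoms: 4-methylbenzenesulfonohydrazide Cc1ccc(cc1)S(=O)(=O)NN
Why: Hydrazone formation at the strained, more electrophilic cyclobutanone carbonyl in preference to the conjugated, hindered C1 ketone, under weakly acidic, non-nucleophilic conditions that avoid retro-Claisen opening of the non-enolizable β-diketone.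

Step 15
Reactants: 25 C5 (4-methylbenzenesulfonyl)hydrazone of 24
Product: 28 (4R,5S,7R,9R,10R,11R)-9-acetoxy-7-[(tert-butyldimethylsilyl)oxy]longipin-2-en-1-one, via cyclized hydrazide 26 (not isolated), via diazene 27 (not isolated)
Conditions: Fe(acac)3 (0.5 equiv), PhSiH3 (3 equiv), EtOH, 0.01 M, 60 °C; then NaOAc (5 equiv), 80 °C
Reagents that add atoms: none
Why: Hydrogen-atom transfer from the iron hydride to the terminal CH2 (C13) of the isopropenyl group gives the tertiary C6 radical, which adds to the hydrazone carbon C5; the hydrazinyl radical is reduced to hydrazide 26, and NaOAc then eliminates sulfinate to diazene 27, which loses N2 and leaves C5–H. The closest known reaction type is the iron-hydride-initiated reductive radical cyclization of alkene-tethered ketone sulfonylhydrazones, combined with the sulfinate/N2 extrusion known from reductive alkylation of sulfonylhydrazones. The seven-membered ring (C5, C6, C7, C8, C9, C10 and C4 or C11) closes in the 7-exo-trig mode, helped by the cis-1,3 arrangement across the cyclobutane that holds C9 within reach of C5. The only new stereocenter, C5, is dictated by the bridge: C6 can bond only on the cyclobutane face anti to the C1–C3 enone bridge, so nitrogen and then hydrogen occupy the syn face. The step needs H-atom transfer to the electron-rich 1,1-disubstituted alkene instead of the enone, and bond formation at C5 without opening of the four-membered ring; the first is secured by the electron-poor, trisubstituted enone, the second by using C=N instead of C=O as acceptor, which gives a stabilized nitrogen radical instead of a cyclobutyloxy radical prone to β-scission.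

Step 16
Reactants: 28 (4R,5S,7R,9R,10R,11R)-9-acetoxy-7-[(tert-butyldimethylsilyl)oxy]longipin-2-en-1-one
Product: 29 (4R,5S,7R,9R,10R,11R)-9-acetoxy-7-hydroxylongipin-2-en-1-one
Conditions: HF·pyridine, pyridine, THF, 0 °C to rt
Reagents that add atoms: none
Why: Fluoride-induced desilylation under buffered acidic conditions, which avoid the basic media in which the C9 acetate could migrate to the freed C7 hydroxyl.

Step 17
Reactants: 29 (4R,5S,7R,9R,10R,11R)-9-acetoxy-7-hydroxylongipin-2-en-1-one; 30 (Z)-2-methylbut-2-enoic acid (angelic acid)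
Product: 32 (4R,5S,7R,9R,10R,11R)-9-acetoxy-7-[(Z)-2-methylbut-2-enoyloxy]longipin-2-en-1-one, via mixed anhydride 31 (not isolated)
Conditions: 30, 2,4,6-trichlorobenzoyl chloride, Et3N, toluene, rt; then 29, 80 °C
Reagents that add atoms: none
Why: Yamaguchi esterification, in which the hindered C7 hydroxyl attacks the less shielded angeloyl carbonyl of the mixed anhydride and the absence of a nucleophilic catalyst limits Z to E isomerization.

**Compound list**

1 | 1,1-diethoxy-3-methylbut-2-ene | CC(C)=CC(OCC)OCC | starting material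
2 | (E)-4,4-diethoxy-2-methylbut-2-enal | O=C/C(C)=C/C(OCC)OCC | intermediate
3 | 3-methylbut-3-en-2-one | CC(=O)C(C)=C | starting material
4 | enol diisopinocampheylborinate of 3 | C=C(C)C(=C)OB([C@@H]1C[C@@H]2C[C@@H](C2(C)C)[C@H]1C)[C@@H]1C[C@@H]2C[C@@H](C2(C)C)[C@H]1C | intermediate
5 | boron aldolate (O-diisopinocampheylboryl derivative of 6) | C=C(C)C(=O)C[C@@H](OB([C@@H]1C[C@@H]2C[C@@H](C2(C)C)[C@H]1C)[C@@H]1C[C@@H]2C[C@@H](C2(C)C)[C@H]1C)/C(C)=C/C(OCC)OCC | intermediate
6 | (5R,6E)-8,8-diethoxy-5-hydroxy-2,6-dimethylocta-1,6-dien-3-one | C=C(C)C(=O)C[C@@H](O)/C(C)=C/C(OCC)OCC | intermediate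
7 | (3R,5R,6E)-8,8-diethoxy-3-hydroxy-2,6-dimethylocta-1,6-dien-5-yl acetate | C=C(C)[C@H](O)C[C@@H](OC(C)=O)/C(C)=C/C(OCC)OCC | intermediate
8 | (3R,5R,6E)-3-[(tert-butyldimethylsilyl)oxy]-8,8-diethoxy-2,6-dimethylocta-1,6-dien-5-yl acetate | C=C(C)[C@H](O[Si](C)(C)C(C)(C)C)C[C@@H](OC(C)=O)/C(C)=C/C(OCC)OCC | intermediate
9 | (2E,4R,6R)-6-[(tert-butyldimethylsilyl)oxy]-3,7-dimethyl-1-oxoocta-2,7-dien-4-yl acetate | C=C(C)[C@H](O[Si](C)(C)C(C)(C)C)C[C@@H](OC(C)=O)/C(C)=C/C=O | intermediate
10 | 3-methylbut-2-enoyl chloride | CC(C)=CC(Cl)=O | starting material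
11 | prop-2-en-1-ol | C=CCO | starting material
12 | prop-2-en-1-yl 3-methylbut-2-enoate | CC(C)=CC(=O)OCC=C | intermediate
13 | lithium dienolate of 12 (O–Li cis to C3) | C=C(C)/C=C(/OCC=C)O[Li] | intermediate
14 | tert-butyl{[(1Z)-3-methyl-1-(prop-2-en-1-yloxy)buta-1,3-dien-1-yl]oxy}dimethylsilane | C=C(C)/C=C(/OCC=C)O[Si](C)(C)C(C)(C)C | intermediate
15 | 5-O-trichlorosilyl ether of 16 | C=C(C)[C@H](O[Si](C)(C)C(C)(C)C)C[C@@H](OC(C)=O)/C(C)=C/[C@@H](O[Si](Cl)(Cl)Cl)C/C(C)=C/C(=O)OCC=C | intermediate
16 | prop-2-en-1-yl (2E,5S,6E,8R,10R)-8-acetoxy-10-[(tert-butyldimethylsilyl)oxy]-5-hydroxy-3,7,11-trimethyldodeca-2,6,11-trienoate | C=C(C)[C@H](O[Si](C)(C)C(C)(C)C)C[C@@H](OC(C)=O)/C(C)=C/[C@@H](O)C/C(C)=C/C(=O)OCC=C | intermediate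
17 | prop-2-en-1-yl (2E,5S,6E,8R,10R)-8-acetoxy-10-[(tert-butyldimethylsilyl)oxy]-3,7,11-trimethyl-5-[(triethylsilyl)oxy]dodeca-2,6,11-trienoate | C=C(C)[C@H](O[Si](C)(C)C(C)(C)C)C[C@@H](OC(C)=O)/C(C)=C/[C@@H](O[Si](CC)(CC)CC)C/C(C)=C/C(=O)OCC=C | intermediate
18 | (2E,5S,6E,8R,10R)-8-acetoxy-10-[(tert-butyldimethylsilyl)oxy]-3,7,11-trimethyl-5-[(triethylsilyl)oxy]dodeca-2,6,11-trienoic acid | C=C(C)[C@H](O[Si](C)(C)C(C)(C)C)C[C@@H](OC(C)=O)/C(C)=C/[C@@H](O[Si](CC)(CC)CC)C/C(C)=C/C(O)=O | intermediate
19 | acid chloride of 18 | C=C(C)[C@H](O[Si](C)(C)C(C)(C)C)C[C@@H](OC(C)=O)/C(C)=C/[C@@H](O[Si](CC)(CC)CC)C/C(C)=C/C(Cl)=O | intermediate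
20 | vinylketene: (5S,6E,8R,10R)-8-acetoxy-10-[(tert-butyldimethylsilyl)oxy]-7,11-dimethyl-3-methylidene-5-[(triethylsilyl)oxy]dodeca-1,6,11-trien-1-one | C=C(C)[C@H](O[Si](C)(C)C(C)(C)C)C[C@@H](OC(C)=O)/C(C)=C/[C@@H](O[Si](CC)(CC)CC)CC(=C)C=C=O | intermediate
21 | (1S,7R,9R)-9-acetoxy-7-[(tert-butyldimethylsilyl)oxy]-1-[(triethylsilyl)oxy]-5,6-secolongipina-3(12),6(13)-dien-5-one (C15 methyl syn to the C1–C3 bridge; chain anti; OTES on the side of the C5 carbonyl) | C=C(C)[C@H](O[Si](C)(C)C(C)(C)C)C[C@@H](OC(C)=O)[C@@]2(C)[C@@H]3[C@@H](O[Si](CC)(CC)CC)CC(=C)[C@H]2C3=O | intermediate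
22 | (1S,7R,9R)-9-acetoxy-7-[(tert-butyldimethylsilyl)oxy]-1-hydroxy-5,6-secolongipina-3(12),6(13)-dien-5-one | C=C(C)[C@H](O[Si](C)(C)C(C)(C)C)C[C@@H](OC(C)=O)[C@@]2(C)[C@@H]3[C@@H](O)CC(=C)[C@H]2C3=O | intermediate
23 | (7R,9R)-9-acetoxy-7-[(tert-butyldimethylsilyl)oxy]-5,6-secolongipina-3(12),6(13)-diene-1,5-dione | C=C(C)[C@H](O[Si](C)(C)C(C)(C)C)C[C@@H](OC(C)=O)[C@@]2(C)[C@@H]3C(=O)CC(=C)[C@H]2C3=O | intermediate
24 | (7R,9R)-9-acetoxy-7-[(tert-butyldimethylsilyl)oxy]-5,6-secolongipina-2,6(13)-diene-1,5-dione | C=C(C)[C@H](O[Si](C)(C)C(C)(C)C)C[C@@H](OC(C)=O)[C@@]2(C)[C@@H]3C(=O)C=C(C)[C@H]2C3=O | intermediate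
25 | C5 (4-methylbenzenesulfonyl)hydrazone of 24 | C=C(C)[C@H](O[Si](C)(C)C(C)(C)C)C[C@@H](OC(C)=O)[C@@]2(C)[C@@H]3C(=O)C=C(C)[C@H]2C3=NNS(=O)(=O)c1ccc(C)cc1 | intermediate
26 | cyclized hydrazide: 9-acetoxy-7-[(tert-butyldimethylsilyl)oxy]-5-[2-(4-methylbenzenesulfonyl)hydrazinyl]longipin-2-en-1-one (N on C5 syn to the enone bridge) | CC(C)(C)[Si](C)(C)O[C@@H]1C[C@@H](OC(C)=O)[C@@]2(C)[C@@H]3C(=O)C=C(C)[C@H]2[C@]3(NNS(=O)(=O)c4ccc(C)cc4)C1(C)C | intermediate
27 | diazene: 9-acetoxy-7-[(tert-butyldimethylsilyl)oxy]-5-diazenyllongipin-2-en-1-one | CC(C)(C)[Si](C)(C)O[C@@H]1C[C@@H](OC(C)=O)[C@@]2(C)[C@@H]3C(=O)C=C(C)[C@H]2[C@]3(N=N)C1(C)C | intermediate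
28 | (4R,5S,7R,9R,10R,11R)-9-acetoxy-7-[(tert-butyldimethylsilyl)oxy]longipin-2-en-1-one | CC(C)(C)[Si](C)(C)O[C@@H]1C[C@@H](OC(C)=O)[C@@]2(C)[C@@H]3C(=O)C=C(C)[C@H]2[C@@H]3C1(C)C | intermediate
29 | (4R,5S,7R,9R,10R,11R)-9-acetoxy-7-hydroxylongipin-2-en-1-one | O[C@@H]1C[C@@H](OC(C)=O)[C@@]2(C)[C@@H]3C(=O)C=C(C)[C@H]2[C@@H]3C1(C)C | intermediate
30 | (Z)-2-methylbut-2-enoic acid (angelic acid) | C/C=C(/C)C(=O)O | starting material
31 | (Z)-2-methylbut-2-enoic 2,4,6-trichlorobenzoic anhydride | C/C=C(/C)C(=O)OC(=O)c1c(Cl)cc(Cl)cc1Cl | intermediate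
32 | (4R,5S,7R,9R,10R,11R)-9-acetoxy-7-[(Z)-2-methylbut-2-enoyloxy]longipin-2-en-1-one | C/C=C(/C)C(=O)O[C@@H]1C[C@@H](OC(C)=O)[C@@]2(C)[C@@H]3C(=O)C=C(C)[C@H]2[C@@H]3C1(C)C | target

**Step count.** Total: 17 steps. Longest linear sequence: 15 steps (1–5 and 8–17); steps 6–7 form a two-step branch.

**Steps most likely to fail**

1. Step 15 (key step). The 7-exo addition to the hindered C=N may be slower than reduction of the tertiary C6 radical, which would merely hydrogenate the isopropenyl group, or the addition may be reversible. Fallback: diketone 24 is condensed with 1-amino-2-phenylaziridine to the C5 N-(2-phenylaziridin-1-yl)imine F1, a Kim-type radical acceptor. Under the same iron hydride initiation (Fe(acac)3, PhSiH3, EtOH, 60 °C) the C6 radical should add to C5, and the adduct should collapse irreversibly by aziridine opening and loss of styrene and N2 to the C5 radical, which takes up hydrogen. This makes the addition irreversible, needs no elimination stage, and comes back to the route at 28.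

2. Step 11. The vinylketene may oligomerize faster than it adds to the C10=C11 alkene, which is deactivated by two allylic C–O bonds, and facial control by the C1 silyloxy group may erode at 110 °C. Fallback: acid 18 is converted into its chloride as in step 11 and quenched with pyrrolidine to give the pyrrolidine amide F2. Tf2O and 2,4,6-collidine in 1,2-dichloroethane (0 to 80 °C) should convert F2, by O-triflation and γ-deprotonation, into the much more electrophilic vinylketeniminium ion, whose intramolecular [2+2] (Ghosez type) with the same alkene should give the cyclobutaniminium triflate F3. Aqueous NaHCO3 hydrolyses F3 to ketone 21, where the route is rejoined.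

3. Step 17. Slow acylation of the hindered C7 hydroxyl (next to quaternary C6) may allow Z to E isomerization of the angeloyl unit to the tiglate, and 1,3-acetyl migration from O9 to O7. Fallback: alcohol 29 is esterified with 2-[bis(2,2,2-trifluoroethoxy)phosphoryl]propanoic acid (DCC, DMAP, CH2Cl2, 0 °C) to the phosphonate ester F4. A Still–Gennari olefination of F4 with acetaldehyde (KN(SiMe3)2, 18-crown-6, THF, −78 °C) then builds the (Z)-2-methylbut-2-enoate on the substrate and gives 32.

Further compounds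
F1 | step 15 | C5 N-(2-phenylaziridin-1-yl)imine of 24 (either configuration at the aziridine carbon) | C=C(C)[C@H](O[Si](C)(C)C(C)(C)C)C[C@@H](OC(C)=O)[C@@]2(C)[C@@H]3C(=O)C=C(C)[C@H]2C3=NN1CC1c1ccccc1
F2 | step 11 | pyrrolidine amide of 18 | C=C(C)[C@H](O[Si](C)(C)C(C)(C)C)C[C@@H](OC(C)=O)/C(C)=C/[C@@H](O[Si](CC)(CC)CC)C/C(C)=C/C(=O)N1CCCC1
F3 | step 11 | C5 pyrrolidinium-ylidene (cyclobutaniminium) triflate corresponding to 21 | C=C(C)[C@H](O[Si](C)(C)C(C)(C)C)C[C@@H](OC(C)=O)[C@@]2(C)[C@@H]3[C@@H](O[Si](CC)(CC)CC)CC(=C)[C@H]2C3=[N+]1CCCC1.[O-]S(=O)(=O)C(F)(F)F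
F4 | step 17 | 7-O-{2-[bis(2,2,2-trifluoroethoxy)phosphoryl]propanoyl} derivative of 29 (mixture at the phosphonate α-carbon) | CC(C(=O)O[C@@H]1C[C@@H](OC(C)=O)[C@@]2(C)[C@@H]3C(=O)C=C(C)[C@H]2[C@@H]3C1(C)C)P(=O)(OCC(F)(F)F)OCC(F)(F)F
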